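## Retrosynthetic overview

1. Isochromene numbering is used (O2, C1, C3, C4, C4a, C5–C8, C8a; ring A = carbocycle, ring B = pyran). Target 28 comes from bis-silyl ether 27 by desilylation.
2. Ring A closes last at C8a–C8: an alkenylmagnesium made from the C8a–I bond of 23 attacks the dioxolanone carbonyl, pivalaldehyde leaves, and the freed C7 alkoxide is butyrylated in the same flask.
3. C4a=C5 comes from substitution at C-4 of the 4-methoxypyrylium salt of γ-pyrone 10 by the enolate of ketone 19.
4. Key disconnection C6–C7: carbene-catalysed radical–radical acylation of the lactic-acid-derived dioxolanonyl radical (from bromide 13) with aldehyde 16. The tert-butyl acetal centre relays the lactate configuration to the quaternary C7.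
5. Ring B is built first (furfural + 3-chloropropan-1-ol, furan-to-pyranone ring expansion), ring A second. Starting materials: furfural, 3-chloropropan-1-ol, (S)-lactic acid, glycolaldehyde dimer, butanoyl chloride.

Assumption: the single stereocentre of the SMILES (C7) is S by CIP analysis; TBS = tert-butyldimethylsilyl throughout.

## Route

Step 1
Reactants: 1 furfural; 2 3-chloropropan-1-ol
Product: 4 1-(furan-2-yl)butane-1,4-diol (racemic), via Normant reagent 3 (not isolated)
Conditions: 2, iPrMgCl (1.0 equiv), THF, −20 °C; Mg turnings, reflux; then 1, 0 °C → rt; H2O work-up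
Reagents that add atoms: none
Why: Grignard addition of the O-magnesiated 3-chloropropanol reagent to the aldehyde installs the three-carbon hydroxy chain without a protecting group, and the new carbinol centre does not matter because it becomes sp2 in step 2.

Step 2
Reactants: 4 1-(furan-2-yl)butane-1,4-diol
Product: 7 3-hydroxy-2-(3-hydroxypropyl)-4H-pyran-4-one, via Achmatowicz hemiacetal 5 (not isolated), via 4-chloropyranone hemiacetal 6 (not isolated)
Conditions: Cl2 (2.1 equiv), H2O/THF, −10 °C; then 95 °C, 3 h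
Reagents that add atoms: water O
Why: Achmatowicz oxidative ring expansion of the furfuryl alcohol, a second chlorination of the enone and hydrolytic isomerisation on heating is the established chlorine-water route from furfuryl alcohols to 3-hydroxy-4-pyranones (maltol-type synthesis), and the primary alcohol is inert to it.

Step 3
Reactants: 7 3-hydroxy-2-(3-hydroxypropyl)-4H-pyran-4-one
Product: 8 2-(3-hydroxypropyl)-3-methoxy-4H-pyran-4-one
Conditions: MeI (1.2 equiv), K2CO3, acetone, 56 °C
Reagents that add atoms: iodomethane CI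
Why: only the acidic enolic 3-OH is deprotonated by K2CO3, so the Williamson O-methylation is selective over the primary alcohol.

Step 4
Reactants: 8 2-(3-hydroxypropyl)-3-methoxy-4H-pyran-4-one
Product: 9 2-(3-hydroxypropyl)-5-iodo-3-methoxy-4H-pyran-4-one
Conditions: NIS (1.1 equiv), TFA (cat.), MeCN, rt, dark
Reagents that add atoms: N-iodosuccinimide O=C1CCC(=O)N1I
Why: electrophilic iodination of a 4-pyranone goes to the carbon alpha to the carbonyl, and C-5 is the only free position of that kind because C-3 carries the methoxy group (electrophilic substitution of a vinylogous ester).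

Step 5
Reactants: 9 2-(3-hydroxypropyl)-5-iodo-3-methoxy-4H-pyran-4-one
Product: 10 2-[3-(tert-butyldimethylsilyloxy)propyl]-5-iodo-3-methoxy-4H-pyran-4-one
Conditions: TBSCl, imidazole, DMF, rt
Reagents that add atoms: tert-butyldimethylsilyl chloride CC(C)(C)[Si](C)(C)Cl
Why: standard silylation masks the primary alcohol against the methylating agent, the bases and the acyl chloride used later.

Step 6
Reactants: 11 (S)-lactic acid
Product: 12 (2S,5S)-2-tert-butyl-5-methyl-1,3-dioxolan-4-one
Conditions: tBuCHO, p-TsOH (cat.), pentane, reflux (Dean–Stark); crystallisation at −78 °C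
Reagents that add atoms: pivalaldehyde CC(C)(C)C=O
Why: Seebach acetalisation gives mainly the cis-dioxolanone (pure after crystallisation), whose new acetal centre stores the lactate configuration (self-regeneration of stereocentres).

Step 7
Reactants: 12 (2S,5S)-2-tert-butyl-5-methyl-1,3-dioxolan-4-one
Product: 13 (2R,5R)-5-bromo-2-tert-butyl-5-methyl-1,3-dioxolan-4-one (Br trans to tert-butyl)
Conditions: NBS (1.1 equiv), AIBN (cat.), CCl4, reflux
Reagents that add atoms: N-bromosuccinimide O=C1CCC(=O)N1Br
Why: Wohl–Ziegler radical bromination removes the weak captodative C5–H and delivers bromine anti to tert-butyl, and the C5 configuration is immaterial because this centre becomes a planar radical in step 9.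

Step 8
Reactants: 14 glycolaldehyde dimer
Product: 16 2-(tert-butyldimethylsilyloxy)acetaldehyde, via glycolaldehyde 15 (not isolated)
Conditions: TBSCl, imidazole, CH2Cl2, rt
Reagents that add atoms: tert-butyldimethylsilyl chloride CC(C)(C)[Si](C)(C)Cl
Why: the dimer equilibrates with the monomer, whose hydroxyl is silylated, which pulls the equilibrium to the monomeric silyl ether (silyl protection).

Step 9
Reactants: 13 (2R,5R)-5-bromo-2-tert-butyl-5-methyl-1,3-dioxolan-4-one; 16 2-(tert-butyldimethylsilyloxy)acetaldehyde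
Product: 19 (2S,5R)-2-tert-butyl-5-[2-(tert-butyldimethylsilyloxy)acetyl]-5-methyl-1,3-dioxolan-4-one, via Breslow enaminol 17 (not isolated), via dioxolanonyl radical 18 (not isolated)
Conditions: 3-(2,6-diisopropylphenyl)-5,6,7,8-tetrahydro-4H-cyclohepta[d]thiazol-3-ium perchlorate (10 mol%), Cs2CO3 (1.1 equiv), DMSO, 40 °C, Ar
Reagents that add atoms: none
Why: Proposed new method: the deprotonated Breslow intermediate from 16 reduces the tertiary alpha-bromo lactone 13 by single-electron transfer, and the persistent ketyl-type radical then couples with the planar captodative dioxolanonyl radical on the face anti to tert-butyl, so the new C6–C7 bond takes the place of the original lactate C–H with retention and fixes the quaternary centre; the closest known reactions are carbene-catalysed radical–radical acylation of tertiary alkyl radicals by aldehydes and the trans-selective trapping of this same dioxolanonyl radical in tin-mediated allylations.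

Step 10
Reactants: 10 2-[3-(tert-butyldimethylsilyloxy)propyl]-5-iodo-3-methoxy-4H-pyran-4-one; 19 (2S,5R)-2-tert-butyl-5-[2-(tert-butyldimethylsilyloxy)acetyl]-5-methyl-1,3-dioxolan-4-one
Product: 23 (2S,5R)-2-tert-butyl-5-{2-(tert-butyldimethylsilyloxy)-2-[5-iodo-3-methoxy-2-(3-(tert-butyldimethylsilyloxy)propyl)-4H-pyran-4-ylidene]acetyl}-5-methyl-1,3-dioxolan-4-one, via pyrylium triflate 20 (not isolated), via lithium enolate 21 (not isolated), via 4H-pyran adduct 22 (not isolated)
Conditions: 10, MeOTf, CH2Cl2, rt; 19, LiN(SiMe3)2, THF, −78 °C; combine, −78 → 0 °C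
Reagents that add atoms: none
Why: O-methylation turns the γ-pyrone into a 4-methoxypyrylium salt whose C-4 undergoes addition–elimination with the only possible enolate of 19 (substitution of 4-alkoxypyrylium salts by carbanions) to give the push–pull 4-ylidene-4H-pyran, in which no stereocentre is formed and the exocyclic alkene equilibrates freely.

Step 11
Reactants: 23 (2S,5R)-2-tert-butyl-5-{2-(tert-butyldimethylsilyloxy)-2-[5-iodo-3-methoxy-2-(3-(tert-butyldimethylsilyloxy)propyl)-4H-pyran-4-ylidene]acetyl}-5-methyl-1,3-dioxolan-4-one; 24 butanoyl chloride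
Product: 27 (7S)-5-(tert-butyldimethylsilyloxy)-3-[3-(tert-butyldimethylsilyloxy)propyl]-4-methoxy-7-methyl-6,8-dioxo-7,8-dihydro-6H-isochromen-7-yl butanoate, via alkenylmagnesium chloride 25 (not isolated), via magnesium alkoxide 26 (not isolated)
Conditions: iPrMgCl·LiCl (1.1 equiv), THF, −78 → −30 °C; then 24, −30 °C → rt
Reagents that add atoms: none
Why: iodine–magnesium exchange gives an alkenylmagnesium that attacks the activated dioxolanone carbonyl in a six-membered Parham-type cyclisation, collapse expels pivalaldehyde, and the tertiary magnesium alkoxide is acylated in the same flask, the C7 centre being untouched because it carries no hydrogen.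

Step 12
Reactants: 27 (7S)-5-(tert-butyldimethylsilyloxy)-3-[3-(tert-butyldimethylsilyloxy)propyl]-4-methoxy-7-methyl-6,8-dioxo-7,8-dihydro-6H-isochromen-7-yl butanoate
Product: 28 (7S)-5-hydroxy-3-(3-hydroxypropyl)-4-methoxy-7-methyl-6,8-dioxo-7,8-dihydro-6H-isochromen-7-yl butanoate
Conditions: HF·pyridine, THF, 0 °C → rt
Reagents that add atoms: none
Why: fluoride-mediated desilylation cleaves the silyl enol ether and the primary silyl ether while the tertiary butanoate and the vinylogous ester core survive the buffered conditions.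

## Compound list

1 | furfural | O=Cc1ccco1 | starting material
2 | 3-chloropropan-1-ol | OCCCCl | starting material
3 | chloromagnesium 3-(chloromagnesio)propan-1-olate (Normant reagent) | Cl[Mg]CCCO[Mg]Cl | intermediate
4 | 1-(furan-2-yl)butane-1,4-diol (racemic) | OCCCC(O)c1ccco1 | intermediate
5 | 6-hydroxy-2-(3-hydroxypropyl)-2H-pyran-3(6H)-one (Achmatowicz hemiacetal) | O=C1C=CC(O)OC1CCCO | intermediate
6 | 4-chloro-6-hydroxy-2-(3-hydroxypropyl)-2H-pyran-3(6H)-one | O=C1C(Cl)=CC(O)OC1CCCO | intermediate
7 | 3-hydroxy-2-(3-hydroxypropyl)-4H-pyran-4-one | O=C1C=COC(CCCO)=C1O | intermediate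
8 | 2-(3-hydroxypropyl)-3-methoxy-4H-pyran-4-one | COC1=C(CCCO)OC=CC1=O | intermediate
9 | 2-(3-hydroxypropyl)-5-iodo-3-methoxy-4H-pyran-4-one | COC1=C(CCCO)OC=C(I)C1=O | intermediate
10 | 2-[3-(tert-butyldimethylsilyloxy)propyl]-5-iodo-3-methoxy-4H-pyran-4-one | COC1=C(CCCO[Si](C)(C)C(C)(C)C)OC=C(I)C1=O | intermediate
11 | (S)-lactic acid | C[C@H](O)C(O)=O | starting material
12 | (2S,5S)-2-tert-butyl-5-methyl-1,3-dioxolan-4-one | C[C@@H]1O[C@H](C(C)(C)C)OC1=O | intermediate
13 | (2R,5R)-5-bromo-2-tert-butyl-5-methyl-1,3-dioxolan-4-one | C[C@]1(Br)O[C@H](C(C)(C)C)OC1=O | intermediate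
14 | glycolaldehyde dimer (1,4-dioxane-2,5-diol) | OC1COC(O)CO1 | starting material
15 | glycolaldehyde | OCC=O | intermediate
16 | 2-(tert-butyldimethylsilyloxy)acetaldehyde | O=CCO[Si](C)(C)C(C)(C)C | intermediate
17 | Breslow enaminol of 16 and the thiazolylidene | CC(C)c1cccc(C(C)C)c1N1C(=C(O)CO[Si](C)(C)C(C)(C)C)SC2=C1CCCCC2 | intermediate
18 | (2S)-2-tert-butyl-5-methyl-4-oxo-1,3-dioxolan-5-yl radical | C[C]1O[C@H](C(C)(C)C)OC1=O | intermediate
19 | (2S,5R)-2-tert-butyl-5-[2-(tert-butyldimethylsilyloxy)acetyl]-5-methyl-1,3-dioxolan-4-one | C[C@]1(C(=O)CO[Si](C)(C)C(C)(C)C)O[C@H](C(C)(C)C)OC1=O | intermediate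
20 | 5-iodo-3,4-dimethoxy-2-[3-(tert-butyldimethylsilyloxy)propyl]pyrylium trifluoromethanesulfonate | COc1c(OC)c(I)c[o+]c1CCCO[Si](C)(C)C(C)(C)C.[O-]S(=O)(=O)C(F)(F)F | intermediate
21 | lithium enolate of 19 | [Li]OC(=CO[Si](C)(C)C(C)(C)C)[C@@]1(C)O[C@H](C(C)(C)C)OC1=O | intermediate
22 | 4-methoxy-4H-pyran adduct of 20 and 21 (epimer mixture at the two new centres) | COC1=C(CCCO[Si](C)(C)C(C)(C)C)OC=C(I)C1(OC)C(O[Si](C)(C)C(C)(C)C)C(=O)[C@@]1(C)O[C@H](C(C)(C)C)OC1=O | intermediate
23 | (2S,5R)-2-tert-butyl-5-{2-(tert-butyldimethylsilyloxy)-2-[5-iodo-3-methoxy-2-(3-(tert-butyldimethylsilyloxy)propyl)-4H-pyran-4-ylidene]acetyl}-5-methyl-1,3-dioxolan-4-one | COC1=C(CCCO[Si](C)(C)C(C)(C)C)OC=C(I)C1=C(O[Si](C)(C)C(C)(C)C)C(=O)[C@@]1(C)O[C@H](C(C)(C)C)OC1=O | intermediate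
24 | butanoyl chloride | CCCC(Cl)=O | starting material
25 | alkenylmagnesium chloride from 23 | COC1=C(CCCO[Si](C)(C)C(C)(C)C)OC=C([Mg]Cl)C1=C(O[Si](C)(C)C(C)(C)C)C(=O)[C@@]1(C)O[C@H](C(C)(C)C)OC1=O | intermediate
26 | chloromagnesium (7S)-5-(tert-butyldimethylsilyloxy)-3-[3-(tert-butyldimethylsilyloxy)propyl]-4-methoxy-7-methyl-6,8-dioxo-7,8-dihydro-6H-isochromen-7-olate | Cl[Mg]O[C@@]1(C)C(=O)C2=COC(CCCO[Si](C)(C)C(C)(C)C)=C(OC)C2=C(O[Si](C)(C)C(C)(C)C)C1=O | intermediate
27 | (7S)-5-(tert-butyldimethylsilyloxy)-3-[3-(tert-butyldimethylsilyloxy)propyl]-4-methoxy-7-methyl-6,8-dioxo-7,8-dihydro-6H-isochromen-7-yl butanoate | CCCC(=O)O[C@@]1(C)C(=O)C2=COC(CCCO[Si](C)(C)C(C)(C)C)=C(OC)C2=C(O[Si](C)(C)C(C)(C)C)C1=O | intermediate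
28 | (7S)-5-hydroxy-3-(3-hydroxypropyl)-4-methoxy-7-methyl-6,8-dioxo-7,8-dihydro-6H-isochromen-7-yl butanoate | CCCC(=O)O[C@@]1(C)C(=O)C2=COC(CCCO)=C(OC)C2=C(O)C1=O | target

## Step count and risks

Total step count: 12. Longest linear sequence: 8 steps (steps 1–5, then 10–12).

Steps most likely to fail: 9, 10 and 11.

Step 9 is the most exposed. Carbonate can eliminate HBr from 13 to the 5-methylene dioxolanone, or electron transfer from the Breslow intermediate may be slow. The fallback keeps the dioxolanonyl radical but captures it at nickel. It sets out from 13 and 16. Aldehyde 16 is oxidised (NaClO2, NaH2PO4, 2-methyl-2-butene) to 2-(tert-butyldimethylsilyloxy)acetic acid F1, which oxalyl chloride converts into 2-(tert-butyldimethylsilyloxy)acetyl chloride F2. F2 is coupled with bromide 13 under reductive conditions (Ni(acac)2, 4,4'-di-tert-butyl-2,2'-bipyridine, Zn, MgCl2, DMA, rt). The alkyl radical is taken up by an acylnickel species, again anti to tert-butyl, and the sequence comes back to the route at 19.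

Step 10 may suffer from attack of the enolate at the unsubstituted alpha-carbon of the pyrylium salt, followed by ring opening. The fallback inverts the order of the two ring-forming bonds. It sets out from 10 and 19. Iodopyranone 10 is treated with iPrMgCl·LiCl (−40 °C) to give [3-methoxy-4-oxo-2-(3-(tert-butyldimethylsilyloxy)propyl)-4H-pyran-5-yl]magnesium chloride F3. F3 is added at −78 °C to lithium enolate 21, in which the ketone of 19 is masked, so that only the dioxolanone carbonyl is attacked. Work-up with loss of pivalaldehyde gives 5-[(2S)-4-(tert-butyldimethylsilyloxy)-2-hydroxy-2-methyl-3-oxobutanoyl]-3-methoxy-2-[3-(tert-butyldimethylsilyloxy)propyl]-4H-pyran-4-one F4. Acylation of the tertiary alcohol with 24 (pyridine, DMAP) gives (2S)-4-(tert-butyldimethylsilyloxy)-1-{5-methoxy-4-oxo-6-[3-(tert-butyldimethylsilyloxy)propyl]-4H-pyran-3-yl}-2-methyl-1,3-dioxobutan-2-yl butanoate F5. Aqueous TFA then condenses the C5 methylene onto the protonated pyranone carbonyl and removes both silyl groups, so this fallback comes back at target 28 and replaces steps 10–12.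

Step 11 may fail if the exchange is slow on the electron-rich alkenyl iodide or if the Grignard reagent adds to a carbonyl group. The fallback sets out from 23. The dioxolanone is opened with sodium pyridine-2-thiolate (THF, 0 °C) and the liberated tertiary alkoxide is trapped with 24 to give S-(pyridin-2-yl) (2R)-2-(butanoyloxy)-4-(tert-butyldimethylsilyloxy)-4-{5-iodo-3-methoxy-2-[3-(tert-butyldimethylsilyloxy)propyl]-4H-pyran-4-ylidene}-2-methyl-3-oxobutanethioate F6. Ring A is then closed by an intramolecular nickel-catalysed reductive ketone synthesis between the alkenyl iodide and the thioester (NiCl2(dme), 2,2'-bipyridine, Zn, DMA, rt). This comes back to the route at 27.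

## Further compounds

F1 | step 9 | 2-(tert-butyldimethylsilyloxy)acetic acid | OC(=O)CO[Si](C)(C)C(C)(C)C
F2 | step 9 | 2-(tert-butyldimethylsilyloxy)acetyl chloride | ClC(=O)CO[Si](C)(C)C(C)(C)C
F3 | step 10 | [3-methoxy-4-oxo-2-(3-(tert-butyldimethylsilyloxy)propyl)-4H-pyran-5-yl]magnesium chloride | COC1=C(CCCO[Si](C)(C)C(C)(C)C)OC=C([Mg]Cl)C1=O
F4 | step 10 | 5-[(2S)-4-(tert-butyldimethylsilyloxy)-2-hydroxy-2-methyl-3-oxobutanoyl]-3-methoxy-2-[3-(tert-butyldimethylsilyloxy)propyl]-4H-pyran-4-one | COC1=C(CCCO[Si](C)(C)C(C)(C)C)OC=C(C(=O)[C@](C)(O)C(=O)CO[Si](C)(C)C(C)(C)C)C1=O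
F5 | step 10 | (2S)-4-(tert-butyldimethylsilyloxy)-1-{5-methoxy-4-oxo-6-[3-(tert-butyldimethylsilyloxy)propyl]-4H-pyran-3-yl}-2-methyl-1,3-dioxobutan-2-yl butanoate | COC1=C(CCCO[Si](C)(C)C(C)(C)C)OC=C(C(=O)[C@](C)(OC(=O)CCC)C(=O)CO[Si](C)(C)C(C)(C)C)C1=O
F6 | step 11 | S-(pyridin-2-yl) (2R)-2-(butanoyloxy)-4-(tert-butyldimethylsilyloxy)-4-{5-iodo-3-methoxy-2-[3-(tert-butyldimethylsilyloxy)propyl]-4H-pyran-4-ylidene}-2-methyl-3-oxobutanethioate | O=C(Sc1ccccn1)[C@](C)(OC(=O)CCC)C(=O)C(O[Si](C)(C)C(C)(C)C)=C1C(I)=COC(CCCO[Si](C)(C)C(C)(C)C)=C1OC
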